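## The problem

The target 26 is an unsymmetrical 3,3''-biflavanone. A 7-hydroxyflavanone (unprimed locants) and a 5,7-dihydroxyflavanone (double-primed locants) are joined by one single bond between C3 and C3'', and each carries a 4-hydroxyphenyl group (ring B) at C2. The four stereocentres C2, C3, C3'' and C2'' are contiguous, (2S,3R,2''S,3''R), and both pyranone rings are 2,3-trans. Within one ring the trans arrangement is also the stable one, so C2 and C3 can hold each other under equilibrating conditions. Nothing biases C3 against C3'', so the relation between the halves must be set under kinetic control and then kept. The halves differ only by the 5''-hydroxyl, so any route through a symmetrical intermediate has to tell two equivalent sites apart. The molecule is fragile: C3 and C3'' are α to ketones, base opens a flavanone to the chalcone by β-elimination of the ring phenoxide, and the C2–O1 bonds are benzylic ethers para to an oxygen donor, which ionise in acid and fragment through quinone methides once the phenol is deprotonated. The enabling feature is that C4 and C4'' are the carboxyl carbons of a 2,3-disubstituted succinic acid, each five atoms from an arene carbon ortho to an ether oxygen (C4a next to O1 on the resorcinol ring, C4a'' next to O1'' on the phloroglucinol ring). Two intramolecular arene acylations can therefore close both pyranone rings after all four stereocentres have been arranged on an open chain.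

## Retrosynthesis

**End game (26 to 25 to 23).** The three O–CH3 bonds of 25 are cut last, and one stage earlier the two ring B hydroxyls are traced back to the C–Br bonds of 23 through the bis-boronate 24. The ring B oxygen is what makes the benzylic ethers acid-labile, so it should be absent during acylation and etherification. An aryl ester would attenuate it but would not survive the peroxide cleavage of the auxiliaries, and the phenoxide so released would expel the neighbouring aryloxy group. Bromine is a mild acceptor, inert to every earlier step, and is exchanged for hydroxyl without strong base. Methyl ethers on ring A survive the acylation and direct it. The forward steps must not use base strong enough to enolise C3 or C3''.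

**Key disconnection (23 to 20).** C4–C4a and C4''–C4a'' are cut together, which removes both heterocycles and leaves the acyclic diacid 20 with all four stereocentres on sp3 carbons of a chain. Cutting O1–C2 and O1''–C2'' instead would require β-hydroxy aryl ketones, which dehydrate and undergo retro-aldol cleavage. Cutting C3–C3'' would require a cross-coupling of two flavanone enolates with no handle on chemo- or stereoselectivity. The forward reaction must acylate each arene ortho to its ether oxygen, go para rather than ortho to methoxy on the resorcinol ring, and leave the benzylic C–O bonds and the α-centres intact.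

**Second ether (20 to 18 to 16 + 17).** The diacid comes from the bis-imide 18 by auxiliary removal, and 18 from alcohol 16 and phenol 17 by cutting C2''–O1''. Forming this alkyl–oxygen bond with inversion lets the carbinol come from a syn-aldol, the most reliable aldol for an imide. Forming the aryl–oxygen bond instead would need the anti-aldol and a metal-mediated arylation of a hindered alcohol. The forward reaction must be a clean SN2 displacement at a congested benzylic carbon without elimination.

**Second aldol (16 to 13 + 5, 13 to 11 + 2).** C2''–C3'' is cut to the bis-imide 13 and aldehyde 5, and 13 is traced to acid 11 and auxiliary 2. A two-directional double aldol on a symmetrical succinyl bis-imide would be shorter. It would, however, leave two free benzylic hydroxyls four atoms from activated acyl groups (a set-up for γ-lactonisation) and would force a statistical first etherification. Building the halves one after the other places each phenol at a defined site. The forward aldol must enolise only the CH2 imide and let the new auxiliary override the neighbouring C3 centre.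

**First ether and tert-butyl ester (11 to 10 to 8 + 9).** The acid 11 is the tert-butyl ester 10 unmasked, and 10 comes from alcohol 8 and phenol 9 by cutting C2–O1 with inversion. The 3-methoxyphenyl ether goes in first because it is the less nucleophilic arene and better tolerates the acidolysis of the ester. The tert-butyl ester is chosen because it does not lactonise with the hydroxyl of 8.

**First aldol (8 to 4 + 5, 4 to 1 + 2).** C2–C3 is cut to the succinyl imide 4 and aldehyde 5, and 4 to mono-tert-butyl succinate 1 and oxazolidinone 2. The (R)-auxiliary is needed: the boron syn-aldol then gives C3 as R and the carbinol C2 as R, which inversion turns into S.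

## Roads not taken

**Alternative 1:** The cut goes through O1–C2 and O1''–C2'' and, behind them, C2–C3 and C2''–C3''. A 1,4-diaryl-1,4-diketone A1 that already carries both rings A on the future C4 and C4'' would be enolised on both sides. The two Z-boron enolates would add to two molecules of 4-(methoxymethoxy)benzaldehyde A2 to give the syn,syn-bis-aldol A3. A3 holds all four stereocentres with the carbinols in the inverted sense, so unmasking the ortho phenols and two intramolecular Mitsunobu closures would finish the rings.
- Merits: it is shorter, it never exposes the benzylic ethers to strong acid, there is no regiochemical question on ring A, and both ring C–O bonds form intramolecularly. In these respects it is better than the chosen plan.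
- Weak points: absolute configuration would rest on a chiral boron reagent acting on a bis-enolate of a 1,4-diketone, one of whose carbonyls is flanked by two ortho oxygens and twisted out of conjugation. The β-hydroxy aryl ketones in A3 dehydrate to chalcones and cleave by retro-aldol under the conditions that activate the hydroxyl. The unsymmetrical A1 is itself several steps away.
- Comparison: the chosen plan is longer but sets each pair of centres with a covalently bound auxiliary of known sense on substrates that cannot dehydrate to a conjugated ketone.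

**Alternative 2:** The cut is C3–C3''. One-electron oxidation of 4-hydroxycinnamic acid A4 couples two radicals at the carbons that become C3 and C3'', and each carboxylate traps the opposite quinone methide, giving the cis-fused dilactone A5.
- Merits: one step from a cheap acid forms the central bond and all four stereocentres. The relative configuration is useful: A5 has the same arrangement as the carbinol centres of 8 and 16, so each benzylic centre would need one inversion, as in the chosen plan. No other road is as short to the carbon skeleton.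
- Weak points: A5 is formed racemic and alongside other coupling modes. Each lactone would have to acylate a different phenol ring and each benzylic C–O would have to be replaced by an aryl ether. Lactones are poor acyl donors, and with free 4-hydroxyphenyl groups the benzylic C–O bonds ionise under the acid needed. The two lactones are equivalent, so two different arenes can only be introduced statistically.
- Comparison: the chosen plan spends more steps but gains enantiocontrol, a programmed difference between the halves, and an acyl donor (the free acid) that cyclises under conditions the electron-poor benzylic ethers tolerate. A5 is also the sink that the chosen route avoids by keeping one carboxyl as a tert-butyl ester.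

**Alternative 3:** The cut is C4a''–C8a'' inside the phloroglucinol ring. A triketo ester chain A6 carried on a finished 7-oxygenated flavanone would cyclise under Mg(OMe)2, the carbon next to C4'' attacking the terminal ester, to give the 2',4',6'-trihydroxychalcone A7. Oxa-Michael closure of A7 would then form the second pyranone ring of 26.
- Merits: the phloroglucinol ring is made under mild base with its oxygens in place, and no Friedel–Crafts step is needed. That is an advantage over the chosen plan for the most electron-rich ring.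
- Weak points: C3 in A6 and A7 is α to a ketone and allylic to an enone, so it is likely to epimerise. The chain can cyclise in aldol as well as Claisen modes. The last closure must set C2'' and C3'' on an α-branched chalcone under reversible conditions, with only the remote C2/C3 pair to direct it. The sequence is the longest of the four.
- Comparison: the chosen plan fixes all four centres before any ring exists and does not rely on remote induction.

Key step: step 9

Remark: flavanone locants (C2, C3, C4; double-primed for the 5,7-dioxygenated half) are used for the corresponding carbons of all open-chain intermediates, and 1, 2, 5, 9 and 17 are taken as purchased.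

## Route

Step 1
Reactants: 1 4-tert-butoxy-4-oxobutanoic acid (mono-tert-butyl succinate); 2 (R)-4-benzyl-1,3-oxazolidin-2-one
Product: 4 tert-butyl 4-[(4R)-4-benzyl-2-oxo-1,3-oxazolidin-3-yl]-4-oxobutanoate, via mixed pivalic anhydride 3 (not isolated)
Conditions: PivCl, Et3N, THF, −20 °C; then 2, LiCl, −20 °C to rt
Reagents that add atoms: none
Why: N-Acylation of an oxazolidinone through a mixed pivalic anhydride (LiCl/Et3N activation of the N–H); attack goes to the unhindered succinyl carbonyl of 3 and the tert-butyl ester is not touched.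

Step 2
Reactants: 4 tert-butyl 4-[(4R)-4-benzyl-2-oxo-1,3-oxazolidin-3-yl]-4-oxobutanoate; 5 4-bromobenzaldehyde
Product: 8 tert-butyl (3R,4R)-3-{[(4R)-4-benzyl-2-oxo-1,3-oxazolidin-3-yl]carbonyl}-4-(4-bromophenyl)-4-hydroxybutanoate, via dibutylboron Z-enolate 6 (not isolated), via dibutylboron aldolate 7 (not isolated)
Conditions: Bu2BOTf, i-Pr2NEt, CH2Cl2, −78 to 0 °C; 5, −78 to 0 °C; then pH 7 buffer, MeOH, 30% H2O2, 0 °C
Reagents that add atoms: none
Why: Evans syn-aldol: soft enolisation gives the Z-enolate 6, which reacts through a closed chair transition state with the auxiliary carbonyl turned away from the enolate oxygen, so the (4R)-benzyl group directs the aldehyde to one face and C2 and C3 are both set R in a syn relation. The tert-butyl ester is too poor an acyl donor to trap the new hydroxyl as a γ-lactone.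

Step 3
Reactants: 8 tert-butyl (3R,4R)-3-{[(4R)-4-benzyl-2-oxo-1,3-oxazolidin-3-yl]carbonyl}-4-(4-bromophenyl)-4-hydroxybutanoate; 9 3-methoxyphenol
Product: 10 tert-butyl (3R,4S)-3-{[(4R)-4-benzyl-2-oxo-1,3-oxazolidin-3-yl]carbonyl}-4-(4-bromophenyl)-4-(3-methoxyphenoxy)butanoate
Conditions: PPh3, DIAD, toluene, 0 °C to rt
Reagents that add atoms: none
Why: Mitsunobu etherification: the benzylic hydroxyl is activated on phosphorus and displaced by the phenoxide in an SN2 step, inverting C2 from R to S. The para-bromine disfavours ionisation of the benzylic centre, and the α-hydrogen of the branched imide is hard to remove because its enolate would suffer allylic strain, which holds back elimination.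

Step 4
Reactants: 10 tert-butyl (3R,4S)-3-{[(4R)-4-benzyl-2-oxo-1,3-oxazolidin-3-yl]carbonyl}-4-(4-bromophenyl)-4-(3-methoxyphenoxy)butanoate
Product: 11 (3R,4S)-3-{[(4R)-4-benzyl-2-oxo-1,3-oxazolidin-3-yl]carbonyl}-4-(4-bromophenyl)-4-(3-methoxyphenoxy)butanoic acid
Conditions: CF3CO2H, Et3SiH, CH2Cl2, 0 °C to rt
Reagents that add atoms: none
Why: Acidolysis of a tert-butyl ester by alkyl–oxygen cleavage; the silane reduces the tert-butyl cation before it can alkylate the electron-rich 3-methoxyphenoxy ring. Imide, aryl ethers and aryl bromide are stable to dilute CF3CO2H at this temperature, and the electron-poor benzylic ether should not ionise.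

Step 5
Reactants: 11 (3R,4S)-3-{[(4R)-4-benzyl-2-oxo-1,3-oxazolidin-3-yl]carbonyl}-4-(4-bromophenyl)-4-(3-methoxyphenoxy)butanoic acid; 2 (R)-4-benzyl-1,3-oxazolidin-2-one
Product: 13 (2R)-1,4-bis[(4R)-4-benzyl-2-oxo-1,3-oxazolidin-3-yl]-2-[(S)-(4-bromophenyl)(3-methoxyphenoxy)methyl]butane-1,4-dione, via mixed pivalic anhydride 12 (not isolated)
Conditions: PivCl, Et3N, THF, −20 °C; then 2, LiCl, −20 °C to rt
Reagents that add atoms: none
Why: The same mixed-anhydride N-acylation as in step 1, now on the unhindered CH2CO2H arm of 11; no base strong enough to enolise the existing β-aryloxy imide is present.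

Step 6
Reactants: 13 (2R)-1,4-bis[(4R)-4-benzyl-2-oxo-1,3-oxazolidin-3-yl]-2-[(S)-(4-bromophenyl)(3-methoxyphenoxy)methyl]butane-1,4-dione; 5 4-bromobenzaldehyde
Product: 16 (2R,3R)-1,4-bis[(4R)-4-benzyl-2-oxo-1,3-oxazolidin-3-yl]-2-[(R)-(4-bromophenyl)(hydroxy)methyl]-3-[(S)-(4-bromophenyl)(3-methoxyphenoxy)methyl]butane-1,4-dione, via dibutylboron Z-enolate 14 (not isolated), via dibutylboron aldolate 15 (not isolated)
Conditions: Bu2BOTf, i-Pr2NEt, CH2Cl2, −78 to 0 °C; 5, −78 to 0 °C; then pH 7 buffer, MeOH, 30% H2O2, 0 °C
Reagents that add atoms: none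
Why: Second Evans syn-aldol: only the CH2 imide can form a Z-enolate (14), since enolisation of the branched imide is blocked by allylic strain, and the aryloxy group is γ to the enolised carbonyl and cannot be expelled. The new auxiliary sets C3'' R and C2'' R in a syn relation through the same chair transition state as in step 2, and reagent control is expected to override the adjacent C3 centre.

Step 7
Reactants: 16 (2R,3R)-1,4-bis[(4R)-4-benzyl-2-oxo-1,3-oxazolidin-3-yl]-2-[(R)-(4-bromophenyl)(hydroxy)methyl]-3-[(S)-(4-bromophenyl)(3-methoxyphenoxy)methyl]butane-1,4-dione; 17 3,5-dimethoxyphenol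
Product: 18 (2R,3R)-1,4-bis[(4R)-4-benzyl-2-oxo-1,3-oxazolidin-3-yl]-2-[(S)-(4-bromophenyl)(3,5-dimethoxyphenoxy)methyl]-3-[(S)-(4-bromophenyl)(3-methoxyphenoxy)methyl]butane-1,4-dione
Conditions: PPh3, DIAD, toluene, 0 °C to rt
Reagents that add atoms: none
Why: Mitsunobu etherification with SN2 inversion, turning C2'' from R to S and completing the (2S,3R,3''R,2''S) array. The 4-bromophenyl group again suppresses ionisation, and both flanking α-hydrogens belong to branched imides that resist enolisation.

Step 8
Reactants: 18 (2R,3R)-1,4-bis[(4R)-4-benzyl-2-oxo-1,3-oxazolidin-3-yl]-2-[(S)-(4-bromophenyl)(3,5-dimethoxyphenoxy)methyl]-3-[(S)-(4-bromophenyl)(3-methoxyphenoxy)methyl]butane-1,4-dione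
Product: 20 (2R,3R)-2-[(S)-(4-bromophenyl)(3,5-dimethoxyphenoxy)methyl]-3-[(S)-(4-bromophenyl)(3-methoxyphenoxy)methyl]butanedioic acid, via bis(peroxy acid) 19 (not isolated)
Conditions: LiOH, 30% H2O2, THF/H2O, 0 °C; then Na2SO3; 1 M HCl
Reagents that add atoms: hydrogen peroxide, OO
Why: Hydroperoxide cleavage of N-acyloxazolidinones: the small, weakly basic and strongly nucleophilic HOO− attacks the exocyclic carbonyl even of branched imides and gives the bis(peroxy acid) 19, which sulfite reduces to the diacid. The α-centres C3 and C3'' should not be enolised under these conditions, so neither epimerisation nor loss of aryloxide is expected, and 2 is recovered.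

Step 9
Reactants: 20 (2R,3R)-2-[(S)-(4-bromophenyl)(3,5-dimethoxyphenoxy)methyl]-3-[(S)-(4-bromophenyl)(3-methoxyphenoxy)methyl]butanedioic acid
Product: 23 (2S,3R)-2-(4-bromophenyl)-3-[(2S,3R)-2-(4-bromophenyl)-5,7-dimethoxy-4-oxochroman-3-yl]-7-methoxychroman-4-one, via cyclic succinic anhydride 21 (not isolated), via monocyclised keto acid 22 (not isolated)
Conditions: (CF3CO)2O, CF3SO3H (10 mol %), CH2Cl2, 0 °C to rt
Reagents that add atoms: none
Why: Trifluoroacetic anhydride dehydrates the like-configured succinic acid to the trans-disubstituted cyclic anhydride 21 (in equilibrium with the mixed trifluoroacetic anhydrides), and protonation by the sulfonic acid turns each anhydride carbonyl into an acylium-type electrophile. The arene carbon ortho to the ether oxygen attacks its own carboxyl carbon, C4a'' on C4'' first because the 3,5-dimethoxyphenoxy ring is the more nucleophilic; the σ-complex loses a proton, and the carboxyl group set free in keto acid 22 is re-activated as a mixed anhydride for the second closure, C4a on C4. The closest known reaction is the intramolecular Friedel–Crafts acylation of 3-aryloxypropanoic acids to chroman-4-ones under (CF3CO)2O or P2O5/MeSO3H. Each ring closes in a 6-exo-trig mode; attack of an arene on the other carboxyl would need a seven-membered ring and should not compete. No stereocentre is created: C2, C3, C3'' and C2'' come unchanged from 20, and epimerisation at C3 or C3'' after closure is not favoured because the 2,3-trans rings formed are also the stable ones. The step needs regioselectivity on the 3-methoxyphenoxy ring, where the position para to methoxy is both more activated and less hindered than the one between the two oxygens. It also needs the benzylic C2–O bonds to survive, which the electron-poor 4-bromophenyl groups and the low temperature should secure. Once a ring has closed, its ketone deactivates that arene against trifluoroacetylation.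

Step 10
Reactants: 23 (2S,3R)-2-(4-bromophenyl)-3-[(2S,3R)-2-(4-bromophenyl)-5,7-dimethoxy-4-oxochroman-3-yl]-7-methoxychroman-4-one
Product: 25 (2S,3R)-2-(4-hydroxyphenyl)-3-[(2S,3R)-2-(4-hydroxyphenyl)-5,7-dimethoxy-4-oxochroman-3-yl]-7-methoxychroman-4-one, via bis(pinacol boronate) 24 (not isolated)
Conditions: Pd(dppf)Cl2, B2pin2, KOAc, 1,4-dioxane, 85 °C; filtration; then 30% H2O2, aq NaHCO3, THF, 0 °C
Reagents that add atoms: hydrogen peroxide, OO
Why: Miyaura borylation (oxidative addition of the C–Br bonds to zerovalent palladium, transmetalation from the acetate-activated diboron, reductive elimination) followed by oxidation of the C–B bonds, in which hydroperoxide adds to boron and the aryl group shifts from boron to oxygen. Only KOAc and bicarbonate are present as bases, so the enolisable C3/C3'' centres and the ring ethers should be left alone.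

Step 11
Reactants: 25 (2S,3R)-2-(4-hydroxyphenyl)-3-[(2S,3R)-2-(4-hydroxyphenyl)-5,7-dimethoxy-4-oxochroman-3-yl]-7-methoxychroman-4-one
Product: 26 (2S,3R)-3-[(2S,3R)-5,7-dihydroxy-2-(4-hydroxyphenyl)-4-oxochroman-3-yl]-7-hydroxy-2-(4-hydroxyphenyl)chroman-4-one
Conditions: BBr3, CH2Cl2, −78 °C to rt; then H2O
Reagents that add atoms: none
Why: Lewis-acid cleavage of aryl methyl ethers: BBr3 coordinates each methoxy oxygen and bromide removes the methyl group by SN2, the 5''-methoxy reacting first through chelation to the C4'' carbonyl; hydrolysis frees the phenols. The ring oxygens O1 and O1'' sit on hindered secondary carbons that bromide should not attack under these conditions, and the ring B phenols are present as electron-poor borate esters during the reaction.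

## Compound list

1 | 4-tert-butoxy-4-oxobutanoic acid (mono-tert-butyl succinate) | CC(C)(C)OC(=O)CCC(=O)O | starting material
2 | (R)-4-benzyl-1,3-oxazolidin-2-one | O=C1N[C@H](Cc2ccccc2)CO1 | starting material
3 | 4-tert-butoxy-4-oxobutanoic pivalic anhydride (formed in situ) | CC(C)(C)OC(=O)CCC(=O)OC(=O)C(C)(C)C | intermediate
4 | tert-butyl 4-[(4R)-4-benzyl-2-oxo-1,3-oxazolidin-3-yl]-4-oxobutanoate | CC(C)(C)OC(=O)CCC(=O)N1[C@H](Cc2ccccc2)COC1=O | intermediate
5 | 4-bromobenzaldehyde | O=Cc1ccc(Br)cc1 | starting material
6 | tert-butyl (3Z)-4-[(4R)-4-benzyl-2-oxo-1,3-oxazolidin-3-yl]-4-[(dibutylboranyl)oxy]but-3-enoate, the Z-boron enolate of 4 (formed in situ) | CCCCB(CCCC)O/C(=C\CC(=O)OC(C)(C)C)N1[C@H](Cc2ccccc2)COC1=O | intermediate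
7 | O-dibutylboryl derivative of 8, (3R,4R) (formed in situ) | CC(C)(C)OC(=O)C[C@H]([C@@H](OB(CCCC)CCCC)c1ccc(Br)cc1)C(=O)N1[C@H](Cc2ccccc2)COC1=O | intermediate
8 | tert-butyl (3R,4R)-3-{[(4R)-4-benzyl-2-oxo-1,3-oxazolidin-3-yl]carbonyl}-4-(4-bromophenyl)-4-hydroxybutanoate | CC(C)(C)OC(=O)C[C@H]([C@@H](O)c1ccc(Br)cc1)C(=O)N1[C@H](Cc2ccccc2)COC1=O | intermediate
9 | 3-methoxyphenol | COc1cccc(O)c1 | starting material
10 | tert-butyl (3R,4S)-3-{[(4R)-4-benzyl-2-oxo-1,3-oxazolidin-3-yl]carbonyl}-4-(4-bromophenyl)-4-(3-methoxyphenoxy)butanoate | CC(C)(C)OC(=O)C[C@H]([C@H](Oc1cccc(OC)c1)c1ccc(Br)cc1)C(=O)N1[C@H](Cc2ccccc2)COC1=O | intermediate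
11 | (3R,4S)-3-{[(4R)-4-benzyl-2-oxo-1,3-oxazolidin-3-yl]carbonyl}-4-(4-bromophenyl)-4-(3-methoxyphenoxy)butanoic acid | OC(=O)C[C@H]([C@H](Oc1cccc(OC)c1)c1ccc(Br)cc1)C(=O)N1[C@H](Cc2ccccc2)COC1=O | intermediate
12 | mixed pivalic anhydride of acid 11 (formed in situ) | CC(C)(C)C(=O)OC(=O)C[C@H]([C@H](Oc1cccc(OC)c1)c1ccc(Br)cc1)C(=O)N1[C@H](Cc2ccccc2)COC1=O | intermediate
13 | (2R)-1,4-bis[(4R)-4-benzyl-2-oxo-1,3-oxazolidin-3-yl]-2-[(S)-(4-bromophenyl)(3-methoxyphenoxy)methyl]butane-1,4-dione | O=C(C[C@H]([C@H](Oc1cccc(OC)c1)c1ccc(Br)cc1)C(=O)N1[C@H](Cc2ccccc2)COC1=O)N1[C@H](Cc2ccccc2)COC1=O | intermediate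
14 | Z-dibutylboron enolate of 13 at its CH2C(=O) arm (formed in situ) | CCCCB(CCCC)O/C(=C\[C@H]([C@H](Oc1cccc(OC)c1)c1ccc(Br)cc1)C(=O)N1[C@H](Cc2ccccc2)COC1=O)N1[C@H](Cc2ccccc2)COC1=O | intermediate
15 | O-dibutylboryl derivative of 16 (formed in situ) | O=C([C@@H]([C@@H](OB(CCCC)CCCC)c1ccc(Br)cc1)[C@H]([C@H](Oc1cccc(OC)c1)c1ccc(Br)cc1)C(=O)N1[C@H](Cc2ccccc2)COC1=O)N1[C@H](Cc2ccccc2)COC1=O | intermediate
16 | (2R,3R)-1,4-bis[(4R)-4-benzyl-2-oxo-1,3-oxazolidin-3-yl]-2-[(R)-(4-bromophenyl)(hydroxy)methyl]-3-[(S)-(4-bromophenyl)(3-methoxyphenoxy)methyl]butane-1,4-dione | O=C([C@@H]([C@@H](O)c1ccc(Br)cc1)[C@H]([C@H](Oc1cccc(OC)c1)c1ccc(Br)cc1)C(=O)N1[C@H](Cc2ccccc2)COC1=O)N1[C@H](Cc2ccccc2)COC1=O | intermediate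
17 | 3,5-dimethoxyphenol | COc1cc(O)cc(OC)c1 | starting material
18 | (2R,3R)-1,4-bis[(4R)-4-benzyl-2-oxo-1,3-oxazolidin-3-yl]-2-[(S)-(4-bromophenyl)(3,5-dimethoxyphenoxy)methyl]-3-[(S)-(4-bromophenyl)(3-methoxyphenoxy)methyl]butane-1,4-dione | O=C([C@@H]([C@H](Oc1cc(OC)cc(OC)c1)c1ccc(Br)cc1)[C@H]([C@H](Oc1cccc(OC)c1)c1ccc(Br)cc1)C(=O)N1[C@H](Cc2ccccc2)COC1=O)N1[C@H](Cc2ccccc2)COC1=O | intermediate
19 | (2R,3R)-2-[(S)-(4-bromophenyl)(3,5-dimethoxyphenoxy)methyl]-3-[(S)-(4-bromophenyl)(3-methoxyphenoxy)methyl]butanebis(peroxoic) acid (formed in situ) | OOC(=O)[C@@H]([C@H](Oc1cc(OC)cc(OC)c1)c1ccc(Br)cc1)[C@H]([C@H](Oc1cccc(OC)c1)c1ccc(Br)cc1)C(=O)OO | intermediate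
20 | (2R,3R)-2-[(S)-(4-bromophenyl)(3,5-dimethoxyphenoxy)methyl]-3-[(S)-(4-bromophenyl)(3-methoxyphenoxy)methyl]butanedioic acid | OC(=O)[C@@H]([C@H](Oc1cc(OC)cc(OC)c1)c1ccc(Br)cc1)[C@H]([C@H](Oc1cccc(OC)c1)c1ccc(Br)cc1)C(=O)O | intermediate
21 | (3R,4R)-3-[(S)-(4-bromophenyl)(3-methoxyphenoxy)methyl]-4-[(S)-(4-bromophenyl)(3,5-dimethoxyphenoxy)methyl]oxolane-2,5-dione (formed in situ) | O=C1OC(=O)[C@@H]([C@H](Oc2cccc(OC)c2)c2ccc(Br)cc2)[C@@H]1[C@H](Oc1cc(OC)cc(OC)c1)c1ccc(Br)cc1 | intermediate
22 | (2R,3S)-2-[(2S,3R)-2-(4-bromophenyl)-5,7-dimethoxy-4-oxochroman-3-yl]-3-(4-bromophenyl)-3-(3-methoxyphenoxy)propanoic acid (formed in situ) | OC(=O)[C@@H]([C@H](Oc1cccc(OC)c1)c1ccc(Br)cc1)[C@H]1C(=O)c2c(OC)cc(OC)cc2O[C@@H]1c1ccc(Br)cc1 | intermediate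
23 | (2S,3R)-2-(4-bromophenyl)-3-[(2S,3R)-2-(4-bromophenyl)-5,7-dimethoxy-4-oxochroman-3-yl]-7-methoxychroman-4-one | O=C1c2ccc(OC)cc2O[C@H](c2ccc(Br)cc2)[C@H]1[C@H]1C(=O)c2c(OC)cc(OC)cc2O[C@@H]1c1ccc(Br)cc1 | intermediate
24 | analogue of 23 in which both bromines are replaced by 4,4,5,5-tetramethyl-1,3,2-dioxaborolan-2-yl groups, (2S,3R,2''S,3''R) (formed in situ) | O=C1c2ccc(OC)cc2O[C@H](c2ccc(B3OC(C)(C)C(C)(C)O3)cc2)[C@H]1[C@H]1C(=O)c2c(OC)cc(OC)cc2O[C@@H]1c1ccc(B2OC(C)(C)C(C)(C)O2)cc1 | intermediate
25 | (2S,3R)-2-(4-hydroxyphenyl)-3-[(2S,3R)-2-(4-hydroxyphenyl)-5,7-dimethoxy-4-oxochroman-3-yl]-7-methoxychroman-4-one | O=C1c2ccc(OC)cc2O[C@H](c2ccc(O)cc2)[C@H]1[C@H]1C(=O)c2c(OC)cc(OC)cc2O[C@@H]1c1ccc(O)cc1 | intermediate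
26 | (2S,3R)-3-[(2S,3R)-5,7-dihydroxy-2-(4-hydroxyphenyl)-4-oxochroman-3-yl]-7-hydroxy-2-(4-hydroxyphenyl)chroman-4-one | O=C1c2ccc(O)cc2O[C@H](c2ccc(O)cc2)[C@H]1[C@H]1C(=O)c2c(O)cc(O)cc2O[C@@H]1c1ccc(O)cc1 | target

## Step count and least certain steps

Total: 11 steps. Longest linear sequence: 11 steps (1 to 26); the route is fully linear, with 2, 5, 9 and 17 entering as purchased reagents.

**Step 9 (key step).** The most likely failure is acid-promoted loss of an aryloxy group before the slower second closure on the resorcinol ring takes place, either by β-elimination from the activated carboxyl derivative or by ionisation of a benzylic C–O bond. Intermolecular trifluoroacetylation of the still open, electron-rich ring, attack ortho instead of para to the methoxy group, and stalling after the first closure are further hazards. The fallback separates the two closures and changes the acyl donor for the second; it sets out from 20 and returns at 23. Compound 20 is treated with trifluoroacetic anhydride alone, which should suffice for the phloroglucinol-type ring, and keto acid 22 is isolated. Under neutral conditions (1-chloro-N,N,2-trimethylprop-1-en-1-amine) 22 is converted into (2R,3S)-2-[(2S,3R)-2-(4-bromophenyl)-5,7-dimethoxy-4-oxochroman-3-yl]-3-(4-bromophenyl)-3-(3-methoxyphenoxy)propanoyl chloride F1, which is cyclised with SnCl4 in CH2Cl2 at low temperature to 23. No anhydride or protic superacid is then in contact with the open resorcinol ring.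

**Step 7.** This is the more demanding of the two etherifications (step 3 is the same reaction on a less congested alcohol). The activated alcohol may undergo elimination to the benzylidene succinate, and substitution is slow at a carbinol flanked by a fully substituted carbon. Participation of a γ-carbonyl oxygen or partial ionisation would erode the inversion. The fallback forms the aryl–oxygen bond with retention on the epimeric carbinol instead of the alkyl–oxygen bond with inversion; it sets out from 11 and returns at 20.
- Acid 11 is joined through its mixed anhydride 12 to (S)-4-benzyl-1,3-oxazolidin-2-one to give the mixed bis-imide (4R)-4-benzyl-3-{(2R)-4-[(4S)-4-benzyl-2-oxo-1,3-oxazolidin-3-yl]-2-[(S)-(4-bromophenyl)(3-methoxyphenoxy)methyl]-4-oxobutanoyl}-1,3-oxazolidin-2-one F2.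
- A MgCl2-catalysed anti-aldol (Et3N, Me3SiCl, EtOAc) with 5 follows. The aldehyde attacks the magnesium-chelated enolate on the face opposite to the one used by the boron enolate, which is why the (S)-auxiliary is needed. It gives the trimethylsilyl ether F3 and, after acidic methanolysis, the anti-alcohol F4, with C3'' R and the carbinol already S.
- Chan–Lam coupling of F4 with (3,5-dimethoxyphenyl)boronic acid and Cu(OAc)2 (pyridine, O2, molecular sieves) gives the bis-ether F5. F5 differs from 18 only in the configuration of one auxiliary and is cleaved as in step 8 to 20.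

**Step 6.** Enolisation may not be selective for the CH2 imide. Enolisation at C3 would expel 3-methoxyphenoxide. The C3 centre may also work against the auxiliary (mismatched facial selectivity), and the new hydroxyl may lactonise onto the C4 imide during work-up. The fallback makes both C–C bonds before any ether exists; it sets out from 2 and returns at 16. Butanedioyl dichloride and two equivalents of lithiated 2 give 1,4-bis[(4R)-4-benzyl-2-oxo-1,3-oxazolidin-3-yl]butane-1,4-dione F6. Double soft enolisation (Bu2BOTf, i-Pr2NEt) and addition of two equivalents of 5 give the C2-symmetric syn,syn-diol (2R,3R)-1,4-bis[(4R)-4-benzyl-2-oxo-1,3-oxazolidin-3-yl]-2,3-bis[(R)-(4-bromophenyl)(hydroxy)methyl]butane-1,4-dione F7. Mitsunobu etherification of F7 with a deficit of 9 gives 16, the two hydroxyls being homotopic. The price is a statistical mono-etherification and a diol prone to lactonisation, which is why this is not the main route.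

**Step 8.** Exocyclic attack at two hindered, branched imides may be slow, which gives time for β-elimination of an aryloxide or for endocyclic opening of the oxazolidinone ring. The fallback replaces peroxide hydrolysis by thiolysis and metal-assisted hydrolysis; it sets out from 18 and returns at 20. LiSEt (from EtSH and n-BuLi, THF, 0 °C), a softer and less basic nucleophile, converts 18 into S,S'-diethyl (2R,3R)-2-[(S)-(4-bromophenyl)(3,5-dimethoxyphenoxy)methyl]-3-[(S)-(4-bromophenyl)(3-methoxyphenoxy)methyl]butanebis(thioate) F8. F8 is hydrolysed with AgNO3 in aqueous THF to 20.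

## Further compounds

F1 | step 9 | (2R,3S)-2-[(2S,3R)-2-(4-bromophenyl)-5,7-dimethoxy-4-oxochroman-3-yl]-3-(4-bromophenyl)-3-(3-methoxyphenoxy)propanoyl chloride | ClC(=O)[C@@H]([C@H](Oc1cccc(OC)c1)c1ccc(Br)cc1)[C@H]1C(=O)c2c(OC)cc(OC)cc2O[C@@H]1c1ccc(Br)cc1
F2 | step 7 | (4R)-4-benzyl-3-{(2R)-4-[(4S)-4-benzyl-2-oxo-1,3-oxazolidin-3-yl]-2-[(S)-(4-bromophenyl)(3-methoxyphenoxy)methyl]-4-oxobutanoyl}-1,3-oxazolidin-2-one | O=C(C[C@H]([C@H](Oc1cccc(OC)c1)c1ccc(Br)cc1)C(=O)N1[C@H](Cc2ccccc2)COC1=O)N1[C@@H](Cc2ccccc2)COC1=O
F3 | step 7 | (2R,3R)-1-[(4S)-4-benzyl-2-oxo-1,3-oxazolidin-3-yl]-4-[(4R)-4-benzyl-2-oxo-1,3-oxazolidin-3-yl]-2-[(S)-(4-bromophenyl)(trimethylsilyloxy)methyl]-3-[(S)-(4-bromophenyl)(3-methoxyphenoxy)methyl]butane-1,4-dione | O=C([C@@H]([C@H](O[Si](C)(C)C)c1ccc(Br)cc1)[C@H]([C@H](Oc1cccc(OC)c1)c1ccc(Br)cc1)C(=O)N1[C@H](Cc2ccccc2)COC1=O)N1[C@@H](Cc2ccccc2)COC1=O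
F4 | step 7 | (2R,3R)-1-[(4S)-4-benzyl-2-oxo-1,3-oxazolidin-3-yl]-4-[(4R)-4-benzyl-2-oxo-1,3-oxazolidin-3-yl]-2-[(S)-(4-bromophenyl)(hydroxy)methyl]-3-[(S)-(4-bromophenyl)(3-methoxyphenoxy)methyl]butane-1,4-dione | O=C([C@@H]([C@H](O)c1ccc(Br)cc1)[C@H]([C@H](Oc1cccc(OC)c1)c1ccc(Br)cc1)C(=O)N1[C@H](Cc2ccccc2)COC1=O)N1[C@@H](Cc2ccccc2)COC1=O
F5 | step 7 | (2R,3R)-1-[(4S)-4-benzyl-2-oxo-1,3-oxazolidin-3-yl]-4-[(4R)-4-benzyl-2-oxo-1,3-oxazolidin-3-yl]-2-[(S)-(4-bromophenyl)(3,5-dimethoxyphenoxy)methyl]-3-[(S)-(4-bromophenyl)(3-methoxyphenoxy)methyl]butane-1,4-dione | O=C([C@@H]([C@H](Oc1cc(OC)cc(OC)c1)c1ccc(Br)cc1)[C@H]([C@H](Oc1cccc(OC)c1)c1ccc(Br)cc1)C(=O)N1[C@H](Cc2ccccc2)COC1=O)N1[C@@H](Cc2ccccc2)COC1=O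
F6 | step 6 | 1,4-bis[(4R)-4-benzyl-2-oxo-1,3-oxazolidin-3-yl]butane-1,4-dione | O=C(CCC(=O)N1[C@H](Cc2ccccc2)COC1=O)N1[C@H](Cc2ccccc2)COC1=O
F7 | step 6 | (2R,3R)-1,4-bis[(4R)-4-benzyl-2-oxo-1,3-oxazolidin-3-yl]-2,3-bis[(R)-(4-bromophenyl)(hydroxy)methyl]butane-1,4-dione | O=C([C@@H]([C@@H](O)c1ccc(Br)cc1)[C@H]([C@@H](O)c1ccc(Br)cc1)C(=O)N1[C@H](Cc2ccccc2)COC1=O)N1[C@H](Cc2ccccc2)COC1=O
F8 | step 8 | S,S'-diethyl (2R,3R)-2-[(S)-(4-bromophenyl)(3,5-dimethoxyphenoxy)methyl]-3-[(S)-(4-bromophenyl)(3-methoxyphenoxy)methyl]butanebis(thioate) | CCSC(=O)[C@@H]([C@H](Oc1cc(OC)cc(OC)c1)c1ccc(Br)cc1)[C@H]([C@H](Oc1cccc(OC)c1)c1ccc(Br)cc1)C(=O)SCC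
A1 | alternative 1 | 1-[2-(allyloxy)-4-(methoxymethoxy)phenyl]-4-[2-(allyloxy)-4,6-bis(methoxymethoxy)phenyl]butane-1,4-dione | C=CCOc1cc(OCOC)ccc1C(=O)CCC(=O)c1c(OCC=C)cc(OCOC)cc1OCOC
A2 | alternative 1 | 4-(methoxymethoxy)benzaldehyde | COCOc1ccc(C=O)cc1
A3 | alternative 1 | syn,syn-bis-aldol of A1 with two molecules of A2, 3R,3''R with both carbinols R | O=C(c1ccc(OCOC)cc1OCC=C)[C@@H]([C@@H](O)c1ccc(OCOC)cc1)[C@H]([C@@H](O)c1ccc(OCOC)cc1)C(=O)c1c(OCC=C)cc(OCOC)cc1OCOC
A4 | alternative 2 | (E)-4-hydroxycinnamic acid | OC(=O)/C=C/c1ccc(O)cc1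
A5 | alternative 2 | (3R,3aR,6R,6aR)-3,6-bis(4-hydroxyphenyl)tetrahydrofuro[3,4-c]furan-1,4-dione | O=C1O[C@@H](c2ccc(O)cc2)[C@H]2[C@@H]1[C@H](c1ccc(O)cc1)OC2=O
A6 | alternative 3 | methyl 3,5,7-trioxo-nonenoate chain on C3 of the protected 7-oxygenated flavanone (open-chain precursor of A7) | O=C1c2ccc(OCOC)cc2O[C@H](c2ccc(OCOC)cc2)[C@H]1/C(=C\c1ccc(OCOC)cc1)C(=O)CC(=O)CC(=O)CC(=O)OC
A7 | alternative 3 | protected 7-oxygenated flavanone carrying a 2',4',6'-trihydroxychalcone at C3 | O=C1c2ccc(OCOC)cc2O[C@H](c2ccc(OCOC)cc2)[C@H]1/C(=C\c1ccc(OCOC)cc1)C(=O)c1c(O)cc(O)cc1O
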